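- The target is what the run is for, yet at the end of noon and dawn it stood at 7.5% and 6.3%, less than the intermediate at 63.0% and 60.0%, so the amount to watch in teal and red is the intermediate.

| setting | noon | dawn | teal | red |
|---|---|---|---|---|
| starting material | 0.25 M | 0.25 M | 0.25 M | 0.25 M |
| solid reagent | 0.50 M | 0.50 M | 0.500 M | 0.500 M |
| free catalyst | 1.2 mM | 1.2 mM | 1.2 mM | 1.2 mM |
| second catalyst | 0.18 mM | 0.18 mM | 0.18 mM | 0.18 mM |
| impurity | 0.26 mM | 0.36 mM | 0.20 mM | 0.30 mM |
| remark | run made earlier | run made earlier |  |  |
| time |  |  | 80 min | 80 min |

| run | time / min | starting material / % | intermediate / % | target / % |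
|---|---|---|---|---|
| noon | 15.0 | 77.1 | 23.0 | 0 |
| noon | 30.0 | 58.8 | 38.1 | 1.0 |
| noon | 50.0 | 44.9 | 52.6 | 3.3 |
| noon | 60.0 | 38.6 | 56.4 | 4.1 |
| noon | 80.0 | 30.0 | 63.0 | 7.5 |
| dawn | 8.00 | 88.3 | 11.4 | 0 |
| dawn | 20.0 | 73.2 | 26.6 | 0.7 |
| dawn | 40.0 | 54.5 | 42.8 | 2.7 |
| dawn | 60.0 | 42.2 | 53.9 | 5.0 |
| dawn | 80.0 | 32.9 | 60.0 | 6.3 |

(each reading ± 0.5 percentage points)

- solid reagent is a solid; its amount is given per volume of the solution
- steps thought possible: free catalyst + impurity -> spent catalyst; starting material + free catalyst <-> free catalyst + intermediate; solid reagent <-> partner; partner + second catalyst + intermediate -> second catalyst + target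
- at the start none of the solid reagent is in solution

1. which of these there is most of at the end, counted by the starting material in it, teal (intermediate / starting material / target)
2. which of these there is most of at the end, counted by the starting material in it, red (intermediate / starting material / target)
3. how much there is at the end of the one of these that leads, in percent of the starting material charged: teal
4. how much there is at the end of the one of these that leads, in percent of the starting material charged: red

- The flasks differ in impurity, so we take each impurity to spend one free catalyst at once, leaving a working catalyst a, the charged free catalyst minus the charged impurity: 1.00 mM in teal.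
- Teal's end then stands at 85.1 min on the noon time θ, which is the time multiplied by a flask's a and divided by noon's a.
- As a test, dawn at 60.0 min has θ of 53.6 min; noon's readings, joined in a straight line, give 42.6% of starting material there, and dawn read 42.2%.
- Counting the small target as in noon, teal's θ lies beyond noon's last reading, so teal's bound from below is 63.0% of intermediate.
- Noon's intermediate rose faster early than late, so we carry its last stretch on straight and take that as our estimate of a bound from above for teal, at 64.7%.
- Red's θ of 76.6 min lies between dawn's end at 71.5 min and noon's 80.0 min, so we bracket red's intermediate between the readings 60.0% and 63.0%.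
- The forecast, holding that “the impurity appears to remove catalyst quickly and stoichiometrically”, named intermediate for both flasks, at 64.5% for teal and 62.2% for red, inside both brackets.
- The flasks give intermediate leading, at 64.1% in teal and 61.6% in red.

    free catalyst + impurity → spent catalyst (k = 5900 M⁻¹ min⁻¹)
    starting material + free catalyst ⇌ free catalyst + intermediate (K = 5.90, k = 19.0 M⁻¹ min⁻¹)
    solid reagent ⇌ partner, rate k3*(cs3 - [partner]) while solid is left; crystals form when [partner] > cs3 (solubility = 17.0 mM, k = 0.0810 min⁻¹)
    partner + second catalyst + intermediate → second catalyst + target (k = 920 M⁻² min⁻¹)

- In teal at 24.3 min, the half-life of intermediate by the partner step is 5.2 h, longer than the run and longer than the 36 min of starting material by the forward step alone. At the end of teal, intermediate is still made 2.44 times faster than it is used, on a free catalyst of 83.3% of its charge, where a gave 83.3%; red's intermediate has moved by 6 points at 1.02 mM of free catalyst, the other amounts and the time held.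
- Teal read at 20 min has θ of 21.3 min, where noon's line gives 69.4% of starting material.
- That flask holds 69.3% of starting material, still leading, and 30.2% of intermediate.

(The runs were generated by integration with constants of no real substance, noise included.)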